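The α-methylene-γ-lactone is stitched onto a preformed ten-membered carbocycle with CO2 as the source of C12 and both lactone oxygens. In one flask, the C11 alkenyl boronate of macrocycle 22 is carboxylated under copper catalysis (C11–C12 bond) and Pd(0) then ionises the C6 methyl carbonate, which is allylic to the C4=C5 ring olefin, so that the new carboxylate closes the five-membered ring at C6 with net retention (O–C6 bond). The precursor already holds all stereocentres: a butyrolactone template spanning C5–C8 sets C6, C7 and C8, and a Nozaki–Hiyama–Kishi closure of the C1–C10 bond forms the ring and C1.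

Key step: step 17

Remark: locants C1–C15 are the germacrane locants of the target (C6 lactone carbinol, C7 ring fusion, C8 acyloxy carbon, C1 secondary carbinol, C4=C5 and C9=C10 ring olefins, C11=C13 exocyclic olefin, C12 lactone carbonyl, C15 hydroxymethyl) and are kept for all intermediates; Bpin = 4,4,5,5-tetramethyl-1,3,2-dioxaborolan-2-yl; the key step is run as one telescoped one-flask operation.

Step 1
Reactants: 1 (Z)-3-iodobut-2-en-1-ol
Product: 2 (Z)-3-iodobut-2-enal
Conditions: MnO2 (15 equiv), CH2Cl2, 23 °C, dark; filtered and used at once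
Reagents that add atoms: none
Why: Allylic alcohol oxidation with activated MnO2 is neutral and heterogeneous, so the enal should form without Z-to-E isomerisation of the iodoalkene that later becomes C9=C10.

Step 2
Reactants: 2 (Z)-3-iodobut-2-enal; 3 ethyl penta-3,4-dienoate
Product: 5 (4R,5S)-5-[(Z)-2-iodoprop-1-en-1-yl]-4-[1-(Bpin)ethenyl]oxolan-2-one (trans-lactone; 7R/8S), via hydroxy ester 4 (not isolated)
Conditions: CuCl (5 mol %), chiral bisphosphine (6 mol %, enantiomer matched to 7R/8S), NaOt-Bu (10 mol %), B2pin2 (1.1 equiv), THF, 22 °C; then p-TsOH·H2O (10 mol %), CH2Cl2, 23 °C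
Reagents that add atoms: bis(pinacolato)diboron, CC1(C)OB(OC1(C)C)B1OC(C)(C)C(C)(C)O1
Why: Copper-catalysed borylative allene–aldehyde coupling, in which L*Cu–Bpin adds to the terminal C=C of the allene (boron to C11) to give a (Z)-2-boryl-allylcopper that adds to the aldehyde at its γ-carbon C7 through a chair transition state, should give the syn adduct with the aldehyde face (C8) chosen by the ligand and C7 set relative to C8 by the chair; acid-catalysed lactonisation then gives the trans-4,5-disubstituted butyrolactone.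

Step 3
Reactants: 5 trans-lactone
Product: 6 (3S,4S,5S)-3-hydroxy-5-[(Z)-2-iodoprop-1-en-1-yl]-4-[1-(Bpin)ethenyl]oxolan-2-one
Conditions: LiHMDS (1.2 equiv), THF, −78 °C; 2-(phenylsulfonyl)-3-phenyloxaziridine (1.5 equiv), −78 °C; NH4Cl
Reagents that add atoms: Davis oxaziridine [2-(benzenesulfonyl)-3-phenyloxaziridine], O=S(=O)(c1ccccc1)N1OC1c1ccccc1
Why: In this Davis enolate hydroxylation the lithium enolate is oxidised on the face anti to the adjacent C7 alkenyl group, so the new C6–O bond should be trans to C7 (all-trans lactone), which is the configuration C6 keeps to the end.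

Step 4
Reactants: 6 α-hydroxy lactone
Product: 7 (3S,4R,5S)-5-[(Z)-2-iodoprop-1-en-1-yl]-4-[1-(Bpin)ethenyl]-3-(triethylsilyloxy)oxolan-2-one
Conditions: TESCl (1.3 equiv), imidazole, DMF, 0 °C
Reagents that add atoms: chlorotriethylsilane, CC[Si](Cl)(CC)CC
Why: Standard silylation of the secondary α-hydroxyl gives a TES ether that survives both hydride reductions and is later the only silyl group cleaved by mild acid.

Step 5
Reactants: 7 TES lactone
Product: 8 (3S,4R,5S)-5-[(Z)-2-iodoprop-1-en-1-yl]-4-[1-(Bpin)ethenyl]-3-(triethylsilyloxy)oxolan-2-ol (anomer mixture)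
Conditions: DIBAL-H (1.1 equiv), CH2Cl2, −78 °C; Rochelle salt
Reagents that add atoms: none
Why: Partial reduction of a γ-lactone with DIBAL-H at −78 °C stops at the aluminium hemiacetal, and the vinyl iodide, boronate and silyl ether are inert under these conditions.

Step 6
Reactants: 9 methyl 5,5-dimethoxypentanoate
Product: 10 methyl 2-bromo-5,5-dimethoxypentanoate (racemic)
Conditions: LDA (1.1 equiv), THF, −78 °C; then (CBrCl2)2 (1.2 equiv), −78 to −40 °C
Reagents that add atoms: 1,2-dibromo-1,1,2,2-tetrachloroethane, BrC(Cl)(Cl)C(Cl)(Cl)Br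
Why: α-Bromination of the ester lithium enolate by an electrophilic bromine donor; the new stereocentre is irrelevant because it becomes the ylide carbon.

Step 7
Reactants: 10 methyl 2-bromo-5,5-dimethoxypentanoate
Product: 12 methyl 5,5-dimethoxy-2-(triphenyl-λ5-phosphanylidene)pentanoate, via phosphonium bromide 11 (not isolated)
Conditions: PPh3 (1.1 equiv), MeCN, 80 °C; then 2 M NaOH, CH2Cl2, 0 °C
Reagents that add atoms: triphenylphosphine, c1ccc(cc1)P(c1ccccc1)c1ccccc1
Why: SN2 quaternisation of triphenylphosphine by the α-bromo ester and deprotonation of the acidic α-proton give the ester-stabilised ylide (classical Wittig reagent preparation).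

Step 8
Reactants: 8 lactol; 12 stabilised ylide
Product: 13 methyl (2E,4R,5R,6S,7Z)-2-(3,3-dimethoxypropyl)-6-hydroxy-8-iodo-5-[1-(Bpin)ethenyl]-4-(triethylsilyloxy)nona-2,7-dienoate
Conditions: toluene, 90 °C
Reagents that add atoms: none
Why: Wittig olefination of the open hydroxy-aldehyde form of the lactol with an α-branched ester-stabilised ylide should give the E-enoate (ester trans to C6, hence C3 cis to C6 as the ring needs) and releases the C8 hydroxyl, while the poorly electrophilic trisubstituted enoate should resist oxa-Michael closure.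

Step 9
Reactants: 13 enoate
Product: 14 (2E,4R,5R,6S,7Z)-2-(3,3-dimethoxypropyl)-8-iodo-5-[1-(Bpin)ethenyl]-4-(triethylsilyloxy)nona-2,7-diene-1,6-diol
Conditions: DIBAL-H (3.5 equiv), CH2Cl2, −78 °C; Rochelle salt
Reagents that add atoms: none
Why: 1,2-Reduction of the enoate by DIBAL-H gives the allylic alcohol (C15), and the acetal, silyl ether, vinyl iodide and boronate are not reduced at −78 °C.

Step 10
Reactants: 14 diol
Product: 15 1-O-TBDPS ether of 14 (C15 OTBDPS; C8 OH free)
Conditions: TBDPSCl (1.05 equiv), imidazole, CH2Cl2, 0 °C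
Reagents that add atoms: tert-butyl(chloro)diphenylsilane, CC(C)(C)[Si](Cl)(c1ccccc1)c1ccccc1
Why: Silylation is selective for the primary allylic C15 hydroxyl over the hindered secondary C8 hydroxyl.

Step 11
Reactants: 15 mono-alcohol; 16 (S)-2-methylbutanoic acid
Product: 17 C8 (2S)-2-methylbutanoate of 15
Conditions: EDC·HCl (1.5 equiv), DMAP (0.2 equiv), CH2Cl2, 0 to 23 °C
Reagents that add atoms: none
Why: Steglich esterification of the only free hydroxyl (C8) by carbodiimide activation at 0 °C avoids a ketene pathway, so the (S) centre of the acid is carried over unchanged.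

Step 12
Reactants: 17 ester
Product: 18 C6 alcohol (17 without the TES group)
Conditions: PPTS (0.2 equiv), MeOH, 0 °C
Reagents that add atoms: none
Why: Acid-catalysed methanolysis cleaves the secondary TES ether far faster than the TBDPS ether, and methanol as solvent keeps the dimethyl acetal intact.

Step 13
Reactants: 18 C6 alcohol
Product: 19 C6 methyl carbonate of 18
Conditions: ClCO2Me (3 equiv), pyridine, DMAP (cat.), CH2Cl2, 0 °C
Reagents that add atoms: methyl chloroformate, COC(=O)Cl
Why: O-Acylation of the allylic C6 alcohol installs the carbonate leaving group for the later π-allyl ionisation without touching the C6 configuration.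

Step 14
Reactants: 19 carbonate
Product: 20 C1 aldehyde (19 with the acetal hydrolysed)
Conditions: PPTS (0.3 equiv), THF/H2O (4:1), 45 °C
Reagents that add atoms: water, O
Why: Mild acetal hydrolysis unveils the C1 aldehyde, and the allylic carbonate, ester, TBDPS ether and boronate tolerate buffered aqueous acid.

Step 15
Reactants: 20 iodo aldehyde
Product: 21 (1S,4E,6R,7R,8R,9Z)-macrocyclic allylic alcohol (ten-membered ring; C1 OH; C6 OCO2Me; C7 1-(Bpin)ethenyl; C8 acyloxy; C15 OTBDPS)
Conditions: CrCl2 (4 equiv), Kishi oxazoline-sulfonamide ligand (4.4 equiv, enantiomer matched to 1S), Et3N, NiCl2·DMP (2 mol %), MeCN, 23 °C, 2 mM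
Reagents that add atoms: none
Why: In this intramolecular Nozaki–Hiyama–Kishi coupling Ni(0) inserts into the C10–I bond with retention of the Z geometry, transmetalation to Cr(III) and addition to the C1 aldehyde close the ten-membered ring, and the chromium-bound chiral sulfonamide ligand together with the cyclic transition state selects the aldehyde face that gives the 1S alcohol.

Step 16
Reactants: 21 macrocyclic alcohol
Product: 22 C1 O-TBS ether of 21
Conditions: TBSOTf (1.5 equiv), 2,6-lutidine, CH2Cl2, −78 °C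
Reagents that add atoms: tert-butyldimethylsilyl triflate, CC(C)(C)[Si](C)(C)OS(=O)(=O)C(F)(F)F
Why: Silylation of the hindered allylic C1 alcohol removes the last protic group that could quench the alkenylcopper intermediate of the key step.

Step 17
Reactants: 22 macrocyclic boronate carbonate
Product: 24 1-O-TBS-15-O-TBDPS ether of the target lactone, via potassium acrylate 23 (not isolated)
Conditions: IPrCuCl (10 mol %), KOt-Bu (1.1 equiv), CO2 (1 atm), THF, 65 °C; then Pd(PPh3)4 (5 mol %), 40 °C
Reagents that add atoms: carbon dioxide, O=C=O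
Why: The alkoxide-activated alkenyl boronate transmetalates to (IPr)Cu–C11, CO2 inserts into the Cu–C bond to form the C11–C12 bond and salt metathesis releases potassium acrylate 23; Pd(0) added to the same flask then ionises the C6 methyl carbonate with inversion to a π-allyl complex spanning C4–C5–C6, and the carboxylate oxygen attacks C6 anti to palladium to form the O–C6 bond. The closest known reaction types are the NHC–copper-catalysed carboxylation of alkenyl boronic esters with CO2 and the palladium-catalysed (Tsuji–Trost) allylic lactonisation of carboxylates. The five-membered lactone closes in the 5-exo mode at the π-allyl terminus C6 (attack at C4 would need a seven-membered ring), and the C4=C5 geometry is kept because syn/anti exchange would require a tertiary σ-palladium at C4. C6 is controlled by double inversion (net retention of the configuration set on the butyrolactone template in step 3), which gives the trans ring fusion with the existing C7 centre, and no other stereocentre is touched. The step needs CO2 insertion to outrun protodeboronation and copper-mediated allyl–alkenyl coupling, and ionisation of the C6 carbonate to outrun that of the allylic C8 ester; the CO2 atmosphere (which also buffers the alkoxide as its carbonate), the silyl protection of both hydroxyls, the addition of palladium only after carboxylation and the far better leaving-group ability of carbonate over carboxylate should secure this.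

Step 18
Reactants: 24 bis-silyl lactone
Product: 25 target, (1S,4E,6R,7R,8R,9Z)-1,15-dihydroxy-8-[(2S)-2-methylbutanoyloxy]germacra-4,9,11(13)-trien-12,6-olide
Conditions: HF·pyridine, pyridine/THF, 0 to 23 °C
Reagents that add atoms: none
Why: Fluoride-mediated cleavage of both silyl ethers under mildly acidic conditions offers no basic nucleophile for conjugate addition to the α-methylene lactone and leaves the ester untouched.

Compound list
1 | (Z)-3-iodobut-2-en-1-ol | OC/C=C(/C)I | starting material
2 | (Z)-3-iodobut-2-enal | O=C/C=C(/C)I | intermediate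
3 | ethyl penta-3,4-dienoate | CCOC(=O)CC=C=C | starting material
4 | ethyl (3R,4S,5Z)-4-hydroxy-6-iodo-3-[1-(Bpin)ethenyl]hept-5-enoate (syn adduct; C7 R, C8 S) | C=C(B1OC(C)(C)C(C)(C)O1)[C@@H](CC(=O)OCC)[C@H](O)/C=C(/C)I | intermediate
5 | (4R,5S)-5-[(Z)-2-iodoprop-1-en-1-yl]-4-[1-(Bpin)ethenyl]oxolan-2-one (4,5-trans) | C=C(B1OC(C)(C)C(C)(C)O1)[C@H]1CC(=O)O[C@@H]1/C=C(/C)I | intermediate
6 | (3S,4S,5S)-3-hydroxy-5-[(Z)-2-iodoprop-1-en-1-yl]-4-[1-(Bpin)ethenyl]oxolan-2-one (all-trans) | C=C(B1OC(C)(C)C(C)(C)O1)[C@H]1[C@H](O)C(=O)O[C@@H]1/C=C(/C)I | intermediate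
7 | (3S,4R,5S)-5-[(Z)-2-iodoprop-1-en-1-yl]-4-[1-(Bpin)ethenyl]-3-(triethylsilyloxy)oxolan-2-one | C=C(B1OC(C)(C)C(C)(C)O1)[C@H]1[C@H](O[Si](CC)(CC)CC)C(=O)O[C@@H]1/C=C(/C)I | intermediate
8 | (3S,4R,5S)-5-[(Z)-2-iodoprop-1-en-1-yl]-4-[1-(Bpin)ethenyl]-3-(triethylsilyloxy)oxolan-2-ol (anomer mixture) | C=C(B1OC(C)(C)C(C)(C)O1)[C@H]1[C@H](O[Si](CC)(CC)CC)C(O)O[C@@H]1/C=C(/C)I | intermediate
9 | methyl 5,5-dimethoxypentanoate | COC(=O)CCCC(OC)OC | starting material
10 | methyl 2-bromo-5,5-dimethoxypentanoate (racemic) | COC(=O)C(Br)CCC(OC)OC | intermediate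
11 | (1,5,5-trimethoxy-1-oxopentan-2-yl)triphenylphosphonium bromide | COC(=O)C(CCC(OC)OC)[P+](c1ccccc1)(c1ccccc1)c1ccccc1.[Br-] | intermediate
12 | methyl 5,5-dimethoxy-2-(triphenyl-λ5-phosphanylidene)pentanoate | COC(=O)C(CCC(OC)OC)=P(c1ccccc1)(c1ccccc1)c1ccccc1 | intermediate
13 | methyl (2E,4R,5R,6S,7Z)-2-(3,3-dimethoxypropyl)-6-hydroxy-8-iodo-5-[1-(Bpin)ethenyl]-4-(triethylsilyloxy)nona-2,7-dienoate (chain C4/C5/C6 = C6/C7/C8) | C=C(B1OC(C)(C)C(C)(C)O1)[C@@H]([C@H](O[Si](CC)(CC)CC)/C=C(/C(=O)OC)CCC(OC)OC)[C@H](O)/C=C(/C)I | intermediate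
14 | (2E,4R,5R,6S,7Z)-2-(3,3-dimethoxypropyl)-8-iodo-5-[1-(Bpin)ethenyl]-4-(triethylsilyloxy)nona-2,7-diene-1,6-diol | C=C(B1OC(C)(C)C(C)(C)O1)[C@@H]([C@H](O[Si](CC)(CC)CC)/C=C(/CO)CCC(OC)OC)[C@H](O)/C=C(/C)I | intermediate
15 | 1-O-(tert-butyldiphenylsilyl) ether of 14 (2E,4R,5R,6S,7Z; chain locants of 14) | C=C(B1OC(C)(C)C(C)(C)O1)[C@@H]([C@H](O[Si](CC)(CC)CC)/C=C(/CO[Si](c1ccccc1)(c1ccccc1)C(C)(C)C)CCC(OC)OC)[C@H](O)/C=C(/C)I | intermediate
16 | (S)-2-methylbutanoic acid | CC[C@H](C)C(=O)O | starting material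
17 | 6-O-[(2S)-2-methylbutanoyl] ester of 15 (2E,4R,5R,6S,7Z; chain locants of 14) | C=C(B1OC(C)(C)C(C)(C)O1)[C@@H]([C@H](O[Si](CC)(CC)CC)/C=C(/CO[Si](c1ccccc1)(c1ccccc1)C(C)(C)C)CCC(OC)OC)[C@H](OC(=O)[C@@H](C)CC)/C=C(/C)I | intermediate
18 | 4-hydroxy compound from 17 by loss of TES (2E,4R,5S,6S,7Z; chain locants of 14; C6 OH free) | C=C(B1OC(C)(C)C(C)(C)O1)[C@@H]([C@H](O)/C=C(/CO[Si](c1ccccc1)(c1ccccc1)C(C)(C)C)CCC(OC)OC)[C@H](OC(=O)[C@@H](C)CC)/C=C(/C)I | intermediate
19 | 4-O-(methoxycarbonyl) derivative of 18 (2E,4R,5R,6S,7Z; C6 methyl carbonate) | C=C(B1OC(C)(C)C(C)(C)O1)[C@@H]([C@H](OC(=O)OC)/C=C(/CO[Si](c1ccccc1)(c1ccccc1)C(C)(C)C)CCC(OC)OC)[C@H](OC(=O)[C@@H](C)CC)/C=C(/C)I | intermediate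
20 | aldehyde from 19, 2-(3-oxopropyl) side chain (2E,4R,5R,6S,7Z; C1 aldehyde) | C=C(B1OC(C)(C)C(C)(C)O1)[C@@H]([C@H](OC(=O)OC)/C=C(/CO[Si](c1ccccc1)(c1ccccc1)C(C)(C)C)CCC=O)[C@H](OC(=O)[C@@H](C)CC)/C=C(/C)I | intermediate
21 | (1S,4E,6R,7R,8R,9Z)-cyclodeca-4,9-diene (germacrane locants) with 1-OH, 4-CH2OTBDPS, 6-OCO2Me, 7-[1-(Bpin)ethenyl], 8-O-[(2S)-2-methylbutanoyl], 10-CH3 | C=C(B1OC(C)(C)C(C)(C)O1)[C@H]2[C@H](OC(=O)OC)/C=C(/CO[Si](c3ccccc3)(c3ccccc3)C(C)(C)C)CC[C@H](O)/C(C)=C\[C@H]2OC(=O)[C@@H](C)CC | intermediate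
22 | 1-O-(tert-butyldimethylsilyl) ether of 21 (1S,4E,6R,7R,8R,9Z) | C=C(B1OC(C)(C)C(C)(C)O1)[C@H]2[C@H](OC(=O)OC)/C=C(/CO[Si](c3ccccc3)(c3ccccc3)C(C)(C)C)CC[C@H](O[Si](C)(C)C(C)(C)C)/C(C)=C\[C@H]2OC(=O)[C@@H](C)CC | intermediate
23 | potassium 2-[(1S,4E,6R,7R,8R,9Z)-macrocyclyl]acrylate (22 with CO2K in place of Bpin) | C=C(C(=O)[O-])[C@H]2[C@H](OC(=O)OC)/C=C(/CO[Si](c3ccccc3)(c3ccccc3)C(C)(C)C)CC[C@H](O[Si](C)(C)C(C)(C)C)/C(C)=C\[C@H]2OC(=O)[C@@H](C)CC.[K+] | intermediate
24 | (1S,4E,6R,7R,8R,9Z)-1-(tert-butyldimethylsilyloxy)-15-(tert-butyldiphenylsilyloxy)-8-[(2S)-2-methylbutanoyloxy]germacra-4,9,11(13)-trien-12,6-olide | C=C1C(=O)O[C@@H]2/C=C(/CO[Si](c3ccccc3)(c3ccccc3)C(C)(C)C)CC[C@H](O[Si](C)(C)C(C)(C)C)/C(C)=C\[C@@H](OC(=O)[C@@H](C)CC)[C@@H]12 | intermediate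
25 | (1S,4E,6R,7R,8R,9Z)-1,15-dihydroxy-8-[(2S)-2-methylbutanoyloxy]germacra-4,9,11(13)-trien-12,6-olide (CNP0526758.1) | C=C1C(=O)O[C@@H]2/C=C(/CO)CC[C@H](O)/C(C)=C\[C@@H](OC(=O)[C@@H](C)CC)[C@@H]12 | target

Total step count: 18. Longest linear sequence: 16 steps (steps 1–5 and 8–18; the ylide branch, steps 6–7, joins at step 8).

Steps most likely to fail

1. Step 17 (key step). The hindered 1,1-disubstituted pinacol boronate may transmetalate slowly or protodeboronate, alkoxide may attack the carbonate or ester before CO2 buffers it, the alkenylcopper may couple with the allylic carbonate across the ring, and the π-allyl stage may lose a β-hydrogen or ionise the C8 ester. Fallback (sets out from 22, comes back at 24): the two bond formations are decoupled and the carbon–carbon bond is made with rhodium instead of copper. [Rh(OH)(cod)]2/dppp, CsF and CO2 (1 atm) in dioxane at 60 °C, followed by acidic work-up, give the isolated 2-[(1S,4E,6R,7R,8R,9Z)-macrocyclyl]acrylic acid F3. Pd2(dba)3·CHCl3/PPh3 with Et3N in THF at 23 °C then lactonises F3 to 24 by the same double-inversion pathway, with the acid purified and the palladium step optimised on its own.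

2. Step 2. Chemoselectivity may be lost (β-boration of the enal, substitution of the vinylic iodide, base-induced isomerisation of the 3,4-dienoate to the conjugated dienoate), or facial selectivity may be poor. Fallback (sets out from 3, uses 2, comes back at 5): copper and alkoxide are avoided. Pt(dba)2/PCy3-catalysed diboration of the terminal C=C of 3 with B2pin2 in toluene at 50 °C gives ethyl (3Z)-4,5-bis(Bpin)pent-3-enoate F1. Chiral phosphoric acid-catalysed allylboration of 2 with F1 (TRIP, 5 mol %, enantiomer chosen for 7R/8S, toluene, −30 °C) passes through the same chair transition state to the syn adduct 4, and TsOH lactonisation gives 5.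

3. Step 15. Facial selectivity at C1 may be poor, oligomers may form instead of the ten-membered ring, or nickel may ionise the allylic carbonate. Fallback (sets out from 21 obtained as a C1 epimer mixture, comes back at 21): the C1 centre is set by reagent-controlled reduction instead of addition. Dess–Martin oxidation gives the (4E,6R,7R,8R,9Z)-macrocyclic C1 enone F2, and Corey–Bakshi–Shibata reduction (Me-CBS oxazaborolidine, catecholborane, toluene, −78 °C) returns the 1S alcohol 21.

Further compounds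
F1 | step 2 | ethyl (3Z)-4,5-bis(4,4,5,5-tetramethyl-1,3,2-dioxaborolan-2-yl)pent-3-enoate | CCOC(=O)C/C=C(\CB1OC(C)(C)C(C)(C)O1)B1OC(C)(C)C(C)(C)O1
F2 | step 15 | (4E,6R,7R,8R,9Z)-macrocyclic enone (21 with C1 ketone) | C=C(B1OC(C)(C)C(C)(C)O1)[C@H]2[C@H](OC(=O)OC)/C=C(/CO[Si](c3ccccc3)(c3ccccc3)C(C)(C)C)CCC(=O)/C(C)=C\[C@H]2OC(=O)[C@@H](C)CC
F3 | step 17 | 2-[(1S,4E,6R,7R,8R,9Z)-macrocyclyl]acrylic acid (22 with CO2H in place of Bpin) | C=C(C(=O)O)[C@H]2[C@H](OC(=O)OC)/C=C(/CO[Si](c3ccccc3)(c3ccccc3)C(C)(C)C)CC[C@H](O[Si](C)(C)C(C)(C)C)/C(C)=C\[C@H]2OC(=O)[C@@H](C)CC
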